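## Retrosynthetic overview

- Lactone A is made last: its cis methyl group by hydrogenation of a butenolide, and C3–C18 by vinylogous Mannich addition of a 2-silyloxyfuran to the C3 iminium ion obtained by partial reduction of a C3 lactam.
- The azepane ring is closed by a formal (4+3) annulation in one flask between a 1-(methoxymethyl)pyrrol-2(5H)-one (C5–N4–C9a) and a 2-silyloxy-1,3-diene (C6–C9) that already carries lactone B. C5–C6 forms by N-acyliminium Mukaiyama–Mannich reaction, C9–C9a by vinylogous Mukaiyama–Michael addition; a temporary C7 ketone is removed afterwards.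
- Enabling feature: N4 is flanked by C5 and C9a. With C3 as a lactam carbonyl, the ring N4–C9a–C1–C2–C3 is a pyrrol-2-one, so the exocyclic N–CH2 (C5) is an N-acyliminium carbon. C9a becomes a nucleophile after enolisation to the aromatic 2-silyloxypyrrole (polarity reversal of an α-amino carbon, then dearomatisation). C6–C9 is an unsubstituted four-carbon chain that tolerates an enone.
- Side chain: C10/C11 by (Z)-pentenylboration of methyl 4-oxobutanoate (lactone B closes at once), C13 by trans-methylation, C6–C8 by cross-metathesis.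
- Ring order: lactone B, pyrrolone ring (bought), azepane (key step), lactone A.

Key step: step 6

Remark: atom numbers are those of the pyrrolo[1,2-a]azepine core (C1–C3, N4, C5–C9, C9a), with C10 bearing the ethyl group, lactone B = C11–C14 (methyl on C13) and lactone A = C18–C21 (methyl on C20); compounds 1, 2, 10 and 19 are assumed to be commercial.

## Route

Step 1
Reactants: 1 methyl 4-oxobutanoate; 2 (Z)-pent-2-ene
Product: 6 (5R)-5-[(3R)-pent-1-en-3-yl]oxolan-2-one, via (Z)-pent-2-enylpotassium 3 (not isolated), via pentenylborane 4 (not isolated), via hydroxy ester 5 (not isolated)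
Conditions: 2, KOt-Bu, n-BuLi, THF, −78 to −45 °C; (−)-Ipc2BOMe [from (+)-α-pinene], −78 °C; BF3·OEt2; 1, −78 °C; HOCH2CH2NH2; p-TsOH (cat.), CH2Cl2, rt
Reagents that add atoms: none
Why: Metalation of 2 at its methyl group and trapping on boron give the (Z)-γ-ethylallyl borane 4, which adds to the aldehyde through a closed chair (Zimmerman–Traxler) transition state in an asymmetric allylboration, so that the Z geometry sets the syn C10/C11 relationship and the isopinocampheyl groups direct attack to the Si face (10R,11R), after which the γ-hydroxy ester 5 lactonises under acid catalysis.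

Step 2
Reactants: 6 (5R)-5-[(3R)-pent-1-en-3-yl]oxolan-2-one
Product: 7 (3S,5R)-3-methyl-5-[(3R)-pent-1-en-3-yl]oxolan-2-one
Conditions: LiN(i-Pr)2, THF, −78 °C; MeI, −78 to −40 °C
Reagents that add atoms: iodomethane CI
Why: Alkylation of the lactone lithium enolate, in which iodomethane approaches the face opposite to the C11 side chain, should give the 2,4-trans lactone (13S).

Step 3
Reactants: 7 (3S,5R)-3-methyl-5-[(3R)-pent-1-en-3-yl]oxolan-2-one
Product: 8 (3S,5R)-3-methyl-5-[(3R,4E)-6-oxohept-4-en-3-yl]oxolan-2-one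
Conditions: but-3-en-2-one (3 equiv), second-generation Hoveyda–Grubbs catalyst (5 mol %), CH2Cl2, 40 °C
Reagents that add atoms: but-3-en-2-one CC(=O)C=C
Why: Olefin cross-metathesis of the terminal alkene with an electron-poor partner is expected to give the E-enone under thermodynamic control, the allylic branching of 7 suppressing its own dimerisation; no stereocentre is formed.

Step 4
Reactants: 8 (3S,5R)-3-methyl-5-[(3R,4E)-6-oxohept-4-en-3-yl]oxolan-2-one
Product: 9 (3S,5R)-5-[(3R,4E)-6-(tert-butyldimethylsilyloxy)hepta-4,6-dien-3-yl]-3-methyloxolan-2-one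
Conditions: t-BuMe2SiOTf, Et3N, CH2Cl2, 0 °C
Reagents that add atoms: tert-butyldimethylsilyl trifluoromethanesulfonate CC(C)(C)[Si](C)(C)OS(=O)(=O)C(F)(F)F
Why: Soft enolisation with a silyl triflate and an amine silylates the ketone, whose only α-hydrogens are those of the methyl group, so that the cross-conjugated 2-silyloxy-1,3-diene forms as a single regioisomer while the less acidic lactone is left alone; no stereocentre is formed.

Step 5
Reactants: 10 1,5-dihydro-2H-pyrrol-2-one
Product: 11 1-(methoxymethyl)-1,5-dihydro-2H-pyrrol-2-one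
Conditions: NaH, THF, 0 °C; MeOCH2Cl
Reagents that add atoms: chloromethyl methyl ether COCCl
Why: N-Alkylation of the lactam sodium salt (the N–H is more acidic than the C5 methylene) installs the N,O-acetal that later serves as N-acyliminium precursor; no stereocentre is formed.

Step 6
Reactants: 9 (3S,5R)-5-[(3R,4E)-6-(tert-butyldimethylsilyloxy)hepta-4,6-dien-3-yl]-3-methyloxolan-2-one; 11 1-(methoxymethyl)-1,5-dihydro-2H-pyrrol-2-one
Product: 16 (9R,9aS)-9-[(1R)-1-[(2R,4S)-4-methyl-5-oxooxolan-2-yl]propyl]-5,6,9,9a-tetrahydro-3H-pyrrolo[1,2-a]azepine-3,7(8H)-dione, via N-acyliminium triflate 12 (not isolated), via Mannich adduct 13 (not isolated), via silyloxypyrrole 14 (not isolated), via silyl enol ether 15 (not isolated)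
Conditions: Me3SiOTf (1.05 equiv), CH2Cl2, −78 to −40 °C; then i-Pr2NEt (1.5 equiv), −78 to −20 °C; 1 M HCl, THF, 0 °C
Reagents that add atoms: none
Why: Me3SiOTf ionises the N,O-acetal of 11 to the N-acyliminium ion 12, which the silyl dienol ether 9 attacks through C6 (Mukaiyama–Mannich amidoalkylation, C5–C6) to give enone 13 and t-BuMe2SiOTf; that silyl triflate and i-Pr2NEt then turn the pyrrol-2(5H)-one into the aromatic 2-silyloxypyrrole 14, whose C9a position adds to the enone β-carbon C9 (intramolecular vinylogous Mukaiyama–Michael addition with dearomatisation, C9–C9a) to give silyl enol ether 15, which is hydrolysed to 16 on work-up. The closest known reactions are the amidoalkylation of silyl enol ethers by N-acyliminium ions and the vinylogous Mukaiyama–Michael additions and silylative cyclisations of 2-silyloxypyrroles; run in sequence they amount to a formal (4+3) annulation of a C–N–C unit with a four-carbon unit. The azepane ring closes in the 7-endo-trig mode onto the s-trans form of the E-enone. C9 is set by 1,2-induction from C10 in a Felkin–Anh arrangement (C11 branch anti to the incoming pyrrole, ethyl group inside), which corresponds to the required 9R configuration. C9a follows from a compact transition state in which the pyrrole ring lies over the enone with H9 and H9a on the same side (cis ring-fusion hydrogens, 9aS). The step needs C6 as the only nucleophilic carbon of 9, which the cross-conjugated enol ether secures; it needs 1,4-addition to a seven-membered ring, which is secured because C8 is vinylic after the Mannich stage (no five-membered ring possible) and attack through the other pyrrole α-carbon would need an eight-membered ring; and it needs dienolisation of the lactam to outrun silylation of the C7 ketone, which the gain of aromaticity should favour.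

Step 7
Reactants: 16 (9R,9aS)-9-[(1R)-1-[(2R,4S)-4-methyl-5-oxooxolan-2-yl]propyl]-5,6,9,9a-tetrahydro-3H-pyrrolo[1,2-a]azepine-3,7(8H)-dione
Product: 17 1,3-dithiolane of the C7 ketone of 16 (C1=C2 double bond and all stereocentres unchanged)
Conditions: HSCH2CH2SH, BF3·OEt2, CH2Cl2, 0 °C to rt
Reagents that add atoms: ethane-1,2-dithiol SCCS
Why: Lewis-acid-catalysed dithioketalisation is selective for the unhindered C7 ketone over the lactone and lactam carbonyl groups, and any thiol that adds to C1 of the unsaturated lactam is removed again in step 8; no stereocentre is formed.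

Step 8
Reactants: 17 1,3-dithiolane of the C7 ketone of 16
Product: 18 (9R,9aS)-9-[(1R)-1-[(2R,4S)-4-methyl-5-oxooxolan-2-yl]propyl]octahydro-3H-pyrrolo[1,2-a]azepin-3-one
Conditions: Raney Ni (W-2), H2 (1 atm), EtOH, reflux
Reagents that add atoms: none
Why: Mozingo reduction, in which hydrogen-saturated Raney nickel cleaves both C–S bonds to leave C7 as a methylene group and also hydrogenates the C1=C2 double bond, without touching a stereocentre.

Step 9
Reactants: 19 3-methylfuran-2(5H)-one
Product: 20 triisopropyl[(3-methylfuran-2-yl)oxy]silane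
Conditions: i-Pr3SiOTf, Et3N, CH2Cl2, 0 °C
Reagents that add atoms: triisopropylsilyl trifluoromethanesulfonate CC(C)[Si](C(C)C)(C(C)C)OS(=O)(=O)C(F)(F)F
Why: Silylation of the butenolide dienolate gives the aromatic 2-silyloxyfuran, the nucleophile for the vinylogous Mannich reaction; no stereocentre is formed.

Step 10
Reactants: 18 (9R,9aS)-9-[(1R)-1-[(2R,4S)-4-methyl-5-oxooxolan-2-yl]propyl]octahydro-3H-pyrrolo[1,2-a]azepin-3-one; 20 triisopropyl[(3-methylfuran-2-yl)oxy]silane
Product: 23 (5S)-3-methyl-5-[(3S,9R,9aS)-9-[(1R)-1-[(2R,4S)-4-methyl-5-oxooxolan-2-yl]propyl]octahydro-1H-pyrrolo[1,2-a]azepin-3-yl]furan-2(5H)-one, via O-silyl hemiaminal 21 (not isolated), via iminium triflate 22 (not isolated)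
Conditions: IrCl(CO)(PPh3)2 (1 mol %), (Me2SiH)2O, toluene, rt; then 20, Me3SiOTf, CH2Cl2, −78 °C; aq NaHCO3
Reagents that add atoms: none
Why: Iridium-catalysed hydrosilylation reduces the tertiary lactam, not the lactone, to the O-silyl hemiaminal 21, which Me3SiOTf ionises to the bicyclic iminium ion 22; in the vinylogous Mannich reaction the silyloxyfuran should attack C3 from the face opposite to the C9a–C9 bond (3,9a-trans, 3S) through the usual open transition state that leads to the threo C3/C18 pair (18S).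

Step 11
Reactants: 23 (5S)-3-methyl-5-[(3S,9R,9aS)-9-[(1R)-1-[(2R,4S)-4-methyl-5-oxooxolan-2-yl]propyl]octahydro-1H-pyrrolo[1,2-a]azepin-3-yl]furan-2(5H)-one
Product: 24 (3S,5S)-3-methyl-5-[(3S,9R,9aS)-9-[(1R)-1-[(2R,4S)-4-methyl-5-oxooxolan-2-yl]propyl]octahydro-1H-pyrrolo[1,2-a]azepin-3-yl]oxolan-2-one (CNP0135535.2)
Conditions: H2 (1 atm), Pd/C, EtOAc, rt
Reagents that add atoms: none
Why: Heterogeneous hydrogenation delivers hydrogen to the butenolide face opposite to the C18 substituent and so should give the cis lactone (20S), while the tertiary amine and lactone B are inert.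

## Compound list

1 | methyl 4-oxobutanoate | COC(=O)CCC=O | starting material
2 | (Z)-pent-2-ene | C/C=C\CC | starting material
3 | (Z)-pent-2-en-1-ylpotassium | CC/C=C\C[K] | intermediate
4 | [(2Z)-pent-2-en-1-yl]bis[(1R,2S,3R,5R)-2,6,6-trimethylbicyclo[3.1.1]heptan-3-yl]borane | CC/C=C\CB([C@@H]1C[C@@H]2C[C@@H](C2(C)C)[C@H]1C)[C@@H]1C[C@@H]2C[C@@H](C2(C)C)[C@H]1C | intermediate
5 | methyl (4R,5R)-5-ethyl-4-hydroxyhept-6-enoate | CC[C@H](C=C)[C@H](O)CCC(=O)OC | intermediate
6 | (5R)-5-[(3R)-pent-1-en-3-yl]oxolan-2-one | CC[C@H](C=C)[C@H]1CCC(=O)O1 | intermediate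
7 | (3S,5R)-3-methyl-5-[(3R)-pent-1-en-3-yl]oxolan-2-one | CC[C@H](C=C)[C@H]1C[C@H](C)C(=O)O1 | intermediate
8 | (3S,5R)-3-methyl-5-[(3R,4E)-6-oxohept-4-en-3-yl]oxolan-2-one | CC[C@H](/C=C/C(C)=O)[C@H]1C[C@H](C)C(=O)O1 | intermediate
9 | (3S,5R)-5-[(3R,4E)-6-(tert-butyldimethylsilyloxy)hepta-4,6-dien-3-yl]-3-methyloxolan-2-one | CC[C@H](/C=C/C(=C)O[Si](C)(C)C(C)(C)C)[C@H]1C[C@H](C)C(=O)O1 | intermediate
10 | 1,5-dihydro-2H-pyrrol-2-one | O=C1C=CCN1 | starting material
11 | 1-(methoxymethyl)-1,5-dihydro-2H-pyrrol-2-one | COCN1CC=CC1=O | intermediate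
12 | 1-methylidene-2-oxo-2,5-dihydro-1H-pyrrol-1-ium trifluoromethanesulfonate | C=[N+]1CC=CC1=O.[O-]S(=O)(=O)C(F)(F)F | intermediate
13 | (3S,5R)-3-methyl-5-[(3R,4E)-6-oxo-8-(2-oxo-2,5-dihydro-1H-pyrrol-1-yl)oct-4-en-3-yl]oxolan-2-one | CC[C@H](/C=C/C(=O)CCN1CC=CC1=O)[C@H]1C[C@H](C)C(=O)O1 | intermediate
14 | (3S,5R)-5-[(3R,4E)-8-[2-(tert-butyldimethylsilyloxy)-1H-pyrrol-1-yl]-6-oxooct-4-en-3-yl]-3-methyloxolan-2-one | CC[C@H](/C=C/C(=O)CCn1cccc1O[Si](C)(C)C(C)(C)C)[C@H]1C[C@H](C)C(=O)O1 | intermediate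
15 | tert-butyldimethylsilyl enol ether (C7–O, C7=C8) of keto lactam 16, same configuration at C9, C9a, C10, C11 and C13 | CC[C@H]([C@H]1C=C(O[Si](C)(C)C(C)(C)C)CCN2[C@H]1C=CC2=O)[C@H]1C[C@H](C)C(=O)O1 | intermediate
16 | (9R,9aS)-9-[(1R)-1-[(2R,4S)-4-methyl-5-oxooxolan-2-yl]propyl]-5,6,9,9a-tetrahydro-3H-pyrrolo[1,2-a]azepine-3,7(8H)-dione | CC[C@H]([C@H]1CC(=O)CCN2[C@H]1C=CC2=O)[C@H]1C[C@H](C)C(=O)O1 | intermediate
17 | 1,3-dithiolane of the C7 ketone of 16 (spiro at C7, C1=C2 retained, 9R,9aS) | CC[C@H]([C@H]1CC2(SCCS2)CCN2[C@H]1C=CC2=O)[C@H]1C[C@H](C)C(=O)O1 | intermediate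
18 | (9R,9aS)-9-[(1R)-1-[(2R,4S)-4-methyl-5-oxooxolan-2-yl]propyl]octahydro-3H-pyrrolo[1,2-a]azepin-3-one | CC[C@H]([C@H]1CCCCN2[C@H]1CCC2=O)[C@H]1C[C@H](C)C(=O)O1 | intermediate
19 | 3-methylfuran-2(5H)-one | CC1=CCOC1=O | starting material
20 | triisopropyl[(3-methylfuran-2-yl)oxy]silane | Cc1ccoc1O[Si](C(C)C)(C(C)C)C(C)C | intermediate
21 | O-(1,1,3,3-tetramethyldisiloxanyl) hemiaminal of lactam 18 (C3–H, C3–OSi; mixture at C3) | CC[C@H]([C@H]1CCCCN2[C@H]1CCC2O[Si](C)(C)O[SiH](C)C)[C@H]1C[C@H](C)C(=O)O1 | intermediate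
22 | bicyclic iminium (N4=C3) trifluoromethanesulfonate derived from 18 | CC[C@H]([C@H]1CCCC[N+]2[C@H]1CCC=2)[C@H]1C[C@H](C)C(=O)O1.[O-]S(=O)(=O)C(F)(F)F | intermediate
23 | (5S)-3-methyl-5-[(3S,9R,9aS)-9-[(1R)-1-[(2R,4S)-4-methyl-5-oxooxolan-2-yl]propyl]octahydro-1H-pyrrolo[1,2-a]azepin-3-yl]furan-2(5H)-one | CC[C@H]([C@H]1CCCCN2[C@H]1CC[C@H]2[C@@H]1C=C(C)C(=O)O1)[C@H]1C[C@H](C)C(=O)O1 | intermediate
24 | (3S,5S)-3-methyl-5-[(3S,9R,9aS)-9-[(1R)-1-[(2R,4S)-4-methyl-5-oxooxolan-2-yl]propyl]octahydro-1H-pyrrolo[1,2-a]azepin-3-yl]oxolan-2-one | CC[C@H]([C@H]1CCCCN2[C@H]1CC[C@H]2[C@@H]1C[C@H](C)C(=O)O1)[C@H]1C[C@H](C)C(=O)O1 | target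

## Step count and risks

Total steps: 11. Longest linear sequence: 9 steps (steps 1, 2, 3, 4, 6, 7, 8, 10, 11).

Steps most likely to fail:

**Step 6.** In the second stage the C7 ketone of 13 may be silylated in competition with dienolisation of the lactam, which would stop the ring closure; the ring closure itself may also show poor facial selectivity at C9 and C9a. The fallback sets out from 7 and comes back at 18, building the same ring from separate, known reactions. Cross-metathesis of 7 with acrolein (second-generation Hoveyda–Grubbs catalyst) should give the E-enal F1. Iminium-catalysed vinylogous Mukaiyama–Michael addition of commercial tert-butyl 2-(tert-butyldimethylsilyloxy)pyrrole-1-carboxylate (5-benzyl-2-tert-butyl-3-methylimidazolidin-4-one trifluoroacetate, the enantiomer that gives 9R) should give the Michael adduct aldehyde F2, with C9 under catalyst control. Wittig methylenation (Ph3P=CH2) gives the terminal alkene F3, TFA removes the carbamate to give the N–H lactam F4, and NaH with allyl bromide gives the N-allyl lactam F5. Ring-closing metathesis (second-generation Grubbs catalyst) closes the azepine as the bicyclic diene lactam F6, and hydrogenation (H2, Pd/C) returns to 18.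

**Step 1.** Metalation of 2 at C4 instead of C1, or loss of the Z geometry of the allyl metal, would erode the regio- and diastereoselectivity of the allylboration. The fallback sets out from 1 and comes back at 6. (S)-4-Benzyl-1,3-oxazolidin-2-one is acylated (n-BuLi, butanoyl chloride) to the N-butanoyl oxazolidinone F7. Its dibutylboron enolate (Bu2BOTf, i-Pr2NEt) adds to 1 in an Evans syn-aldol reaction and the adduct lactonises (p-TsOH) to the imide lactone F8. LiSEt gives the thioester F9, Fukuyama reduction (Et3SiH, Pd/C) gives the aldehyde F10, and Wittig methylenation (Ph3P=CH2) returns to 6.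

**Step 3.** Metathesis of the allylically branched alkene may be slow, so that self-metathesis of the enone partner and catalyst decay take over. The fallback sets out from 7 and comes back at 8. Ozonolysis (O3, CH2Cl2, −78 °C; Me2S) gives the aldehyde F11, and a Wittig reaction with Ph3P=CHC(O)CH3 should return to 8 as the E-enone.

Further compounds
F1 | step 6 | (2E,4R)-4-[(2R,4S)-4-methyl-5-oxooxolan-2-yl]hex-2-enal | CC[C@H](/C=C/C=O)[C@H]1C[C@H](C)C(=O)O1
F2 | step 6 | tert-butyl (2S)-2-[(3R,4R)-4-[(2R,4S)-4-methyl-5-oxooxolan-2-yl]-1-oxohexan-3-yl]-5-oxo-2,5-dihydro-1H-pyrrole-1-carboxylate | CC[C@H]([C@@H](CC=O)[C@@H]1C=CC(=O)N1C(=O)OC(C)(C)C)[C@H]1C[C@H](C)C(=O)O1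
F3 | step 6 | tert-butyl (2S)-2-[(3R,4R)-3-[(2R,4S)-4-methyl-5-oxooxolan-2-yl]hept-6-en-4-yl]-5-oxo-2,5-dihydro-1H-pyrrole-1-carboxylate | CC[C@H]([C@@H](CC=C)[C@@H]1C=CC(=O)N1C(=O)OC(C)(C)C)[C@H]1C[C@H](C)C(=O)O1
F4 | step 6 | (5S)-5-[(3R,4R)-3-[(2R,4S)-4-methyl-5-oxooxolan-2-yl]hept-6-en-4-yl]-1,5-dihydro-2H-pyrrol-2-one | CC[C@H]([C@@H](CC=C)[C@@H]1C=CC(=O)N1)[C@H]1C[C@H](C)C(=O)O1
F5 | step 6 | (5S)-5-[(3R,4R)-3-[(2R,4S)-4-methyl-5-oxooxolan-2-yl]hept-6-en-4-yl]-1-(prop-2-en-1-yl)-1,5-dihydro-2H-pyrrol-2-one | CC[C@H]([C@@H](CC=C)[C@@H]1C=CC(=O)N1CC=C)[C@H]1C[C@H](C)C(=O)O1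
F6 | step 6 | (9R,9aS)-9-[(1R)-1-[(2R,4S)-4-methyl-5-oxooxolan-2-yl]propyl]-5,8,9,9a-tetrahydro-3H-pyrrolo[1,2-a]azepin-3-one | CC[C@H]([C@H]1CC=CCN2[C@H]1C=CC2=O)[C@H]1C[C@H](C)C(=O)O1
F7 | step 1 | (4S)-4-benzyl-3-butanoyl-1,3-oxazolidin-2-one | CCCC(=O)N1[C@@H](Cc2ccccc2)COC1=O
F8 | step 1 | (4S)-4-benzyl-3-[(2S)-2-[(2R)-5-oxooxolan-2-yl]butanoyl]-1,3-oxazolidin-2-one | CC[C@H](C(=O)N1[C@@H](Cc2ccccc2)COC1=O)[C@H]1CCC(=O)O1
F9 | step 1 | S-ethyl (2S)-2-[(2R)-5-oxooxolan-2-yl]butanethioate | CC[C@H](C(=O)SCC)[C@H]1CCC(=O)O1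
F10 | step 1 | (2S)-2-[(2R)-5-oxooxolan-2-yl]butanal | CC[C@H](C=O)[C@H]1CCC(=O)O1
F11 | step 3 | (2S)-2-[(2R,4S)-4-methyl-5-oxooxolan-2-yl]butanal | CC[C@H](C=O)[C@H]1C[C@H](C)C(=O)O1
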